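| setting | east | north | summer | autumn | midnight | dawn | dusk |
|---|---|---|---|---|---|---|---|
| J | 0.10 M | 0.10 M | 0.10 M (fed, over 2.5 min) | 0.10 M | 0.10 M | 0.10 M (fed, over 15 s) | 0.10 M |
| Z | 1.2 equiv | 1.2 equiv | 1.20 equiv | 1.20 equiv (in portions, 2, over 2.5 min) | 1.20 equiv | 1.20 equiv | 1.20 equiv (fed, over 2.5 min) |
| E | 1.3 equiv | 0.65 equiv | 1.30 equiv | 1.30 equiv | 1.30 equiv | 1.30 equiv | 1.30 equiv |
| Q | 0.10 M | 0.10 M | 0.100 M | 0.100 M | 0.100 M | 0.100 M | 0.100 M |
| remark | run made earlier | run made earlier | all else is in the flask from the start; the feed brings no volume worth counting | first portion at the start, last at 2.5 min | everything together at the start | all else is in the flask from the start; the feed brings no volume worth counting | all else is in the flask from the start; the feed brings no volume worth counting |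
| time |  |  | 4.0 min | 4.0 min | 4.0 min | 4.0 min | 4.0 min |

east run (percent of the J charged)

| time / min | L / % | X / % |
|---|---|---|
| 0.200 | 8 | 3 |
| 0.417 | 17 | 17 |
| 1.00 | 20 | 32 |
| 2.50 | 17 | 42 |

north run (percent of the J charged)

| time / s | L / % | X / % |
|---|---|---|
| 20.0 | 8 | 11 |
| 40.0 | 12 | 14 |
| 50.0 | 13 | 17 |
| 80.0 | 15 | 28 |

(readings scatter by 2 percentage points)

- percent here means J units held: one L counts as two

* the flask that comes out highest in amount of L, in percent of the J charged, or "all alike" when all lie within 1.5 percentage points (summer / autumn / midnight / dawn / dusk / all alike)
* L at the end, in percent of the J charged, summer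
* L at the end, in percent of the J charged, autumn
* L at the end, in percent of the J charged, midnight
* L at the end, in percent of the J charged, dawn
* L at the end, in percent of the J charged, dusk

**First instants.** The easy step to read is the start of east, where J, Z, E and Q stand together and X and L appear within seconds: counted in J units, their sum is 11.0% at 0.200 min and 34.0% at 0.417 min. That sum reads 59.0% at 2.50 min, and interpolation puts half of this reading at 0.375 min, a half-time of take-up with the scatter of its readings.

**Feed against take-up.** Dividing feed time by this half-time gives 6.67 for the slow feeds of summer and dusk and 0.667 for the quick feed of dawn; the first is the dose number, feed time over half-time of take-up. Dawn's value lies below one, so its charge is in before take-up is half done, and dawn should follow midnight, whereas the slow feeds should not.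

**The middle.** North, with 0.65 equiv of E against 1.3 equiv in east, shows at 80.0 s less L than east at 1.00 min, 15% against 20%, and less X, 28% against 32%, though it has run longer. With a scatter of 2 percentage points, this reckoning tentatively takes L to form where J meets X.

**The end.** If J is gone in east, a rival, presumably Q, took the remaining 41.0%. At any moment the rate of J into L over the rate into that rival equals the ratio of their rate constants, not read here, times X over Q, with J itself cancelling, and this comparison drifts towards L as X grows. So this reckoning ranks summer first, where J arrives among X, then autumn, then dawn with midnight, near east's 17% to 20%, and dusk last, where J stands with its rival while Z is still being fed.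

**The forecast.** It named dusk, with summer 8%, autumn 17%, midnight 15%, dawn 14% and dusk 19%, so it stands opposite this reckoning on summer and dusk. Its ground: “Feeding J slowly keeps J low and lets reagent waste away, so summer has much less L”.

**The flasks.** Summer ended highest with 39.1% of L, beside autumn 25.5%, midnight 20.0%, dawn 21.9% and dusk 14.5%.

    E + D → X (k = 0.320 /M/s)
    J + Q → G (k = 0.550 /M/s)
    J + X → L (k = 2.30 /M/s)
    J + Z → D (k = 0.660 /M/s)

In dusk, with dose number 6.67, the half-life of J at 0.175 min was 0.33 min by Q against 2.6 min by Z, and dusk ended with G at 72.8% and X at 12.7%. Dawn, at 0.667, ended with X at 40.6%, where midnight ended with X at 42.0%.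

(The data stem from a simulated flask for substances that don't exist; the scatter is artificial.)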